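No rate constant is known for these flasks. What can be used are the earlier runs, which share one loading of enzyme and differ in their charge of starting material.

in all of them: enzyme 0.017 mol%

| run | starting material | second substrate | remark | time |
|---|---|---|---|---|
| larch | 0.016 M | 0.90 equiv | run made earlier |  |
| cedar | 0.035 M | 0.90 equiv | run made earlier |  |
| maple | 0.091 M | 0.90 equiv | run made earlier |  |
| summer | 0.068 M | 0.900 equiv |  | 2.5 min |
| spring | 0.050 M | 0.900 equiv |  | 2.5 min |
| midnight | 0.015 M | 0.900 equiv |  | 2.5 min |
| noon | 0.030 M | 0.900 equiv |  | 2.5 min |
| dawn | 0.10 M | 0.900 equiv |  | 2.5 min |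

| larch: time / s | larch: target / % | cedar: time / s | cedar: target / % | maple: time / s | maple: target / % |
|---|---|---|---|---|---|
| 10.0 | 2.8 | 10.0 | 4.8 | 10.0 | 14.0 |
| 25.0 | 1.7 | 25.0 | 7.6 | 25.0 | 19.7 |
| 50.0 | 3.3 | 50.0 | 9.6 | 50.0 | 26.1 |
| 80.0 | 6.9 | 80.0 | 13.5 | 80.0 | 33.7 |
| 120 | 4.4 | 120 | 16.1 | 120 | 39.9 |

(standard deviation of a reading: 1 percentage point)



* the flasks by amount of target, in percent of the starting material charged, highest first, at 2.5 min (summer / spring / midnight / noon / dawn)
* the same order at 8.0 s (summer / spring / midnight / noon / dawn)
* the amount of target, in percent of the starting material charged of the flask you put first, at 2.5 min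
* the amount of target, in percent of the starting material charged of the flask you put last, at 2.5 min

Read across the table of readings first. At the earliest reading, 10.0 s, the runs stand at 2.8 %, 4.8 % and 14.0 %, and at the latest, 120 s, at 4.4 %, 16.1 % and 39.9 %, in the order of their charges both times. So the reckoning here ranks the new flasks by charge at both asked times.

Now read down the maple columns. At 120 s maple has a depth of 0.509: the depth is minus the natural logarithm of the fraction of the charge not yet target. Between 80.0 s and 120 s the maple readings put depth growing with time to the power 0.528, and the cedar readings to the power 0.471. Both readings, with their scatter, lie close to a half , a square root of time.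

Depth also follows the charge, but not exactly: maple holds 2.60 times cedar's charge and 2.90 times its depth. Each end is therefore reckoned from its nearest run, with depth scaled in proportion to the charge and to the square root of time. Dawn, from maple, gets depth 0.626, or 46.5 % target. Larch's last readings, 6.9 % then 4.4 %, scatter, so their mean is taken at their mean time, and midnight gets 6.46 %.

The forecast gives dawn > summer > spring > noon > midnight at 2.5 min and dawn > summer > spring > noon > midnight at 8.0 s, “so the order follows concentration at both times”, with 47 % for dawn and 8 % for midnight, the latter higher than the 6.46 % reckoned here.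

The flasks give dawn > summer > spring > noon > midnight at 2.5 min and dawn > summer > spring > noon > midnight at 8.0 s. Dawn holds 46.7 %, a depth of 0.629 against the 0.626 reckoned, and midnight holds 6.72 %.

    starting material + enzyme ⇌ starting complex (K = 111 /M, k = 2.58 × 10⁵ /M/s)
    second substrate + starting complex ⇌ ternary complex (K = 18.5 /M, k = 72900 /M/s)
    ternary complex → enzyme + target (k = 253 /s)
    second substrate ⇌ dormant form (K = 4.70, k = 0.0847 /s)
    2 enzyme ⇌ resting dimer, settled at all times (K = 7.81 × 10⁶ /M)

A neighbour of dawn, charged with 0.0068 mol% of enzyme instead of 0.017 mol%, takes the same reckoning if its lower loading is read as a slower clock. The time under the square root is then multiplied by the ratio of loadings, and the depth reckoned for dawn shrinks to 0.396 for the neighbour, or 32.7 % target. The neighbour gives 31.8 %. At 2.50 min the neighbour's resting dimer, which in dawn is the resting state of the catalyst, holds 40.5 % of the catalyst against 63.4 % in dawn, and 68 % of the neighbour's starting material stands unbound.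

(The readings come from a simulation for an exercise; scatter was added.)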